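**Strategy.** The 20-methylhenicosyl chain (C1 at the ester OCH2 through C21, methyl branch on C20) is cut at C11–C12 and C14–C15, so that C12–C14 come from propyne. This exploits the unbranched, stereocentre-free methylene run C2–C19: a C13≡C14 triple bond placed there is erased by the final hydrogenation. In a single flask, doubly lithiated propyne attacks the TBS ether of 11-bromoundecanol through its CH2Li end, and the surviving lithium acetylide is coupled with 1-bromo-6-methylheptane once DMPU is added. The precursor set is therefore propyne plus two unhindered primary bromides. The only ring, the catechol benzene ring, is attached afterwards as its dibenzyl-protected acid.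

Key step: step 3

Remark on the chemistry: the 11 + 3 + 8 carbon count (C1–C11, C12–C14, C15–C21 plus the C20 methyl) gives exactly the 22-carbon alcohol of the target, and the target is achiral, so no stereocentre has to be set. TMEDA is included so that the second (methyl) lithiation of propyne goes to completion. The dianion is used in excess over the first bromide, and the second bromide in excess over all remaining carbanion sites.

**Route**

Step 1
Reactants: 1 11-bromoundecan-1-ol
Product: 2 (11-bromoundecyloxy)(tert-butyl)dimethylsilane
Conditions: TBSCl, imidazole, CH2Cl2, 0 °C → rt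
Reagents that add atoms: tert-butyldimethylsilyl chloride, CC(C)(C)[Si](C)(C)Cl
Why: Silyl ether protection of a primary alcohol with TBSCl/imidazole should be fast and leave the primary bromide untouched, and it masks the acidic OH that would otherwise quench the dianion.

Step 2
Reactants: 3 6-methylheptan-1-ol
Product: 4 1-bromo-6-methylheptane
Conditions: PBr3 (0.4 equiv), Et2O, 0 °C → rt
Reagents that add atoms: phosphorus tribromide, BrP(Br)Br
Why: Alcohol-to-bromide substitution with PBr3 proceeds by SN2 displacement of the intermediate phosphite at an unhindered primary carbon, and the branch five carbons away rules out rearrangement.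

Step 3
Reactants: 5 propyne; 2 (11-bromoundecyloxy)(tert-butyl)dimethylsilane; 4 1-bromo-6-methylheptane
Product: 8 tert-butyl-dimethyl-(20-methylhenicos-13-ynyloxy)silane, via 1,3-dilithiopropyne 6 (not isolated), via lithium 14-(TBS-oxy)tetradec-1-ynide 7 (not isolated)
Conditions: propyne (1.5 equiv), n-BuLi (3.0 equiv), TMEDA, Et2O/hexane, −78 → 0 °C; 2 (1.0 equiv), THF, −78 °C → rt; then DMPU, 4 (2.5 equiv), rt → 40 °C; aq. NH4Cl
Reagents that add atoms: none
Why: Propyne is deprotonated first at the acetylenic C–H and then, with TMEDA activation, at the methyl group, giving C,C-dianion 6, whose sp3 carbanion is far more basic and nucleophilic than its sp acetylide end. That CH2Li terminus should displace bromide from 2 by SN2 at low temperature and form C11–C12, leaving lithium acetylide 7, which stays unreactive toward primary bromides in ether/THF until DMPU loosens its aggregates and lets it displace bromide from 4 to form C14–C15. The closest known reaction type is the sequential one-pot dialkylation of the propargyl dianion, ending in a cosolvent-promoted acetylide alkylation. No ring is closed and no stereocentre is created. The selectivity required is site selectivity between the two carbanion centres, so that each bromide ends on its own side; it is secured by the reactivity gap between CH2Li and C≡CLi, by adding 2 first as the limiting partner so that none remains for the acetylide stage, and by withholding DMPU until 4 is introduced. Both electrophiles are unhindered primary bromides and the TBS ether tolerates organolithiums, so elimination and silyl loss should stay minor, and hydrocarbon by-products from the excess dianion are non-polar enough to be removed by chromatography here or after step 4.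

Step 4
Reactants: 8 tert-butyl-dimethyl-(20-methylhenicos-13-ynyloxy)silane
Product: 9 20-methylhenicos-13-yn-1-ol
Conditions: tetrabutylammonium fluoride, THF, 0 °C → rt; H2O work-up
Reagents that add atoms: none
Why: Fluoride-mediated desilylation of a TBS ether is driven by the strong Si–F bond and should not affect the internal alkyne.

Step 5
Reactants: 10 2,3-dihydroxybenzoic acid
Product: 11 benzyl 2,3-bis(benzyloxy)benzoate
Conditions: BnBr (3.5 equiv), K2CO3, DMF, 60 °C, N2
Reagents that add atoms: benzyl bromide, BrCc1ccccc1
Why: Exhaustive Williamson-type O-benzylation of both phenoxides and the carboxylate under K2CO3 should protect the air-sensitive catechol, with excess bromide driving all three positions.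

Step 6
Reactants: 11 benzyl 2,3-bis(benzyloxy)benzoate
Product: 12 2,3-bis(benzyloxy)benzoic acid
Conditions: NaOH, MeOH/THF/H2O, 65 °C; then aq. HCl
Reagents that add atoms: sodium hydroxide, [Na+].[OH-]
Why: Saponification (base-mediated acyl substitution) should cleave only the benzyl ester, since aryl benzyl ethers are inert to hydroxide.

Step 7
Reactants: 9 20-methylhenicos-13-yn-1-ol; 12 2,3-bis(benzyloxy)benzoic acid
Product: 13 20-methylhenicos-13-ynyl 2,3-bis(benzyloxy)benzoate
Conditions: DCC, DMAP (cat.), CH2Cl2, 0 °C → rt
Reagents that add atoms: none
Why: In this Steglich esterification DCC activates the acid as an O-acylisourea and DMAP relays the acyl group to the unhindered primary alcohol, while the alkyne and benzyl ethers are spectators.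

Step 8
Reactants: 13 20-methylhenicos-13-ynyl 2,3-bis(benzyloxy)benzoate
Product: 14 Gentiside A (20-methylhenicosyl 2,3-dihydroxybenzoate)
Conditions: H2 (1 atm), 10% Pd/C, EtOAc, rt
Reagents that add atoms: none
Why: Heterogeneous catalytic hydrogenation over Pd/C should saturate the C13≡C14 alkyne and hydrogenolyse both benzylic C–O bonds in one operation, while the non-benzylic alkyl ester C–O bond stays intact and no stereocentre arises because C13 and C14 become CH2 groups.

**Compound list**

1 | 11-bromoundecan-1-ol | OCCCCCCCCCCCBr | starting material
2 | (11-bromoundecyloxy)(tert-butyl)dimethylsilane | CC(C)(C)[Si](C)(C)OCCCCCCCCCCCBr | intermediate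
3 | 6-methylheptan-1-ol | CC(C)CCCCCO | starting material
4 | 1-bromo-6-methylheptane | CC(C)CCCCCBr | intermediate
5 | propyne | CC#C | starting material
6 | 1,3-dilithiopropyne | [Li]CC#C[Li] | intermediate (not isolated)
7 | tert-butyl-(14-lithiotetradec-13-ynyloxy)dimethylsilane, i.e. lithium 14-(tert-butyldimethylsilyloxy)tetradec-1-ynide | [Li]C#CCCCCCCCCCCCCO[Si](C)(C)C(C)(C)C | intermediate (not isolated)
8 | tert-butyl-dimethyl-(20-methylhenicos-13-ynyloxy)silane | CC(C)CCCCCC#CCCCCCCCCCCCCO[Si](C)(C)C(C)(C)C | intermediate
9 | 20-methylhenicos-13-yn-1-ol | CC(C)CCCCCC#CCCCCCCCCCCCCO | intermediate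
10 | 2,3-dihydroxybenzoic acid | O=C(O)c1cccc(O)c1O | starting material
11 | benzyl 2,3-bis(benzyloxy)benzoate | O=C(OCc1ccccc1)c1cccc(OCc2ccccc2)c1OCc1ccccc1 | intermediate
12 | 2,3-bis(benzyloxy)benzoic acid | O=C(O)c1cccc(OCc2ccccc2)c1OCc1ccccc1 | intermediate
13 | 20-methylhenicos-13-ynyl 2,3-bis(benzyloxy)benzoate | CC(C)CCCCCC#CCCCCCCCCCCCCOC(=O)c1cccc(OCc2ccccc2)c1OCc1ccccc1 | intermediate
14 | Gentiside A, 20-methylhenicosyl 2,3-dihydroxybenzoate (achiral) | CC(C)CCCCCCCCCCCCCCCCCCCOC(=O)c1cccc(O)c1O | target

**Step count and risks**

Total step count: 8. Longest linear sequence: 5 steps (steps 1, 3, 4, 7, 8).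

Steps most likely to fail:

1. Step 3. Incomplete second lithiation of propyne would leave propynyllithium, which gives methyl-capped 2-alkynes in the DMPU stage. Lithium–bromine exchange or E2 elimination on 2 could erode the first alkylation, and the acetylide alkylation could stall. The fallback sets out from 2 and 4 and separates the two C–C bond formations. Commercial 1-(trimethylsilyl)propyne is lithiated at its CH2 group with n-BuLi/TMEDA in THF at low temperature and alkylated with 2 to give tert-butyl-dimethyl-(14-trimethylsilyltetradec-13-ynyloxy)silane F1. K2CO3 in MeOH then removes only the alkynyl silyl group, giving tert-butyl-dimethyl-(tetradec-13-ynyloxy)silane F2. F2 is deprotonated with n-BuLi and alkylated with 4 in THF/DMPU, which returns to the route at 8.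

2. Step 8. Saturation could stall at the C13=C14 olefin, which would co-elute with the product, or hydrogenolysis of the second benzyl ether could lag while the free catechol is exposed for a long time. The fallback sets out from 9 and moves the saturation forward. Alkynol 9 is hydrogenated over Pd/C in EtOAc to 20-methylhenicosan-1-ol F3, whose complete saturation can be verified before it is committed. F3 is esterified with 12 (DCC, DMAP) to give 20-methylhenicosyl 2,3-bis(benzyloxy)benzoate F4. The two benzyl ethers are then cleaved non-reductively with BCl3 and pentamethylbenzene in CH2Cl2 at −78 °C, which arrives directly at 14.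

3. Step 7. The O-acylisourea of the ortho-substituted acid could rearrange to the unreactive N-acylurea before acyl transfer occurs. The fallback sets out from 12 and activates the acid differently. Oxalyl chloride with catalytic DMF in CH2Cl2 converts 12 into 2,3-bis(benzyloxy)benzoyl chloride F5, which acylates alcohol 9 in the presence of Et3N and DMAP and returns to the route at 13.

**Further compounds**

F1 | step 3 | tert-butyl-dimethyl-(14-trimethylsilyltetradec-13-ynyloxy)silane | C[Si](C)(C)C#CCCCCCCCCCCCCO[Si](C)(C)C(C)(C)C
F2 | step 3 | tert-butyl-dimethyl-(tetradec-13-ynyloxy)silane | C#CCCCCCCCCCCCCO[Si](C)(C)C(C)(C)C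
F3 | step 8 | 20-methylhenicosan-1-ol | CC(C)CCCCCCCCCCCCCCCCCCCO
F4 | step 8 | 20-methylhenicosyl 2,3-bis(benzyloxy)benzoate | CC(C)CCCCCCCCCCCCCCCCCCCOC(=O)c1cccc(OCc2ccccc2)c1OCc1ccccc1
F5 | step 7 | 2,3-bis(benzyloxy)benzoyl chloride | O=C(Cl)c1cccc(OCc2ccccc2)c1OCc1ccccc1
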